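## Analysis of the target

Compound 20 is a 7,7a-dihydro-1,3-benzodioxol-5(6H)-one. Ring A is a cyclohexenone: C1 carbonyl, C2 vinylic CH, C3 enol-ether carbon, C4 fully substituted, C5 methylene, C6 allyl-bearing methine. Ring B is the five-membered formaldehyde acetal O3–CH2–O4 fused across C3–C4. C4 carries a 1-arylpropan-2-yl chain (C8 methine with the C9 methyl, C7 benzylic methylene, 3,4,5-trimethoxyphenyl ring C).

There are three stereocentres. C4 (R) is an oxygenated quaternary carbon, C8 (S) is bonded directly to it, and C6 (R) stands 1,3 to C4 across C5, its allyl group trans to the C4 side chain and cis to O4.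

The sensitive points are the vinylogous ester that is also one arm of a formaldehyde acetal (acid-labile, open to addition–elimination at C3), the C6 hydrogen α to the ketone (epimerisable), the terminal alkene and the electron-rich arene.

The synthesis is hard because C4 is a quaternary carbinol-type carbon next to a C8 that has no heteroatom. C8 must therefore be made by enolate alkylation and carried α to a carbonyl without loss, and no ring substituent obviously directs the C6 configuration.

The plan rests on one feature. Without the acetal CH2, ring A is a 4-hydroxycyclohexane-1,3-dione in which the carbonyl carbon C3 is bonded to the tertiary carbinol C4. This acyloin pair inside the six-membered ring is what an acyl-anion equivalent at an aldehyde C3 gives on adding to a C4 ketone, provided C1 is masked.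

## Retrosynthetic reasoning

**20 ⇒ 19.** The two C–O bonds to the acetal carbon (O3–CH2 and O4–CH2) are cut. This carbon is the only atom outside the carbon skeleton, and its removal leaves the enolised hydroxy-dione 19. In 19 the O3 enol and the O4 hydroxyl sit on neighbouring carbons, while O1 cannot reach O4, so only the five-membered formal can close. The forward step must deliver one carbon at the formaldehyde level to both oxygens without touching C6.

**19 ⇒ 18.** The C1 carbonyl is returned to a dioxolane. In 18 C2 is no longer doubly activated and C3 is an isolated ketone next to the tertiary alcohol, which is the α-ketol needed for the key disconnection. The forward step is a hydrolysis.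

**18 ⇒ 17.** The ring bond C3–C4 is cut. It is the only ring bond whose two ends already hold the oxidation levels of an umpolung union (carbonyl at C3, carbinol at C4). Cutting it turns the quaternary centre into a plain ketone and leaves C6 and C8 as ordinary tertiary centres of an open chain. A Claisen-type cut at C1–C2 or C2–C3 would instead require the acyclic tertiary alcohol at C4 to be made first. Forward, an acyl-anion equivalent must be generated at the aldehyde C3 only, add to the C4 ketone on the correct face, and leave C8 (α to that ketone) unenolised.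

**17 ⇒ 16 ⇒ 15.** No skeletal bond is cut. The keto aldehyde is traced to the diol 16 and that to the keto ester 15, because C3 is best carried as an ester through the metal-mediated fragment union and an ester cannot be reduced to the aldehyde selectively beside a ketone.

**15 ⇒ 13 + 4.** The C4–C5 bond is cut. This places C6 and C8 in separate fragments, each needing one auxiliary-controlled alkylation. The ketone appears directly from an acyl donor and an alkyl nucleophile, and only after C1 is already a ketal, so C1 and C4 never have to be told apart. The forward coupling must be neutral enough to spare C8 and must tolerate ester, ketal and alkene; an alkylzinc from iodide 13 and thioester 4 meet this.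

**4 ⇒ 3 ⇒ 1 + 2.** The C7–C8 bond is cut. Benzylation of the enolate of imide 1 with bromide 2 sets C8, and the acyl group of 3 is then released as the thioester.

**13 ⇒ 12 ⇒ 10.** The C5–I bond goes back to the primary alcohol 12 and the dioxolane to the ketone of 10. The ketal is installed before any other ketone exists in the molecule.

**10 ⇒ 9.** The C1–C2 bond is cut. A two-carbon ester enolate adds to the amide carbonyl C1 of 9, which brings in C2 and C3 at once with C3 at the ester level.

**9 ⇒ 8 ⇒ 7 ⇒ 5 + 6.** The C5–C6 bond is cut. Hydroxymethylation of the enolate of imide 7 sets C6 and delivers C5 as the CH2OH handle that later becomes the C–Zn bond. Imide 7 comes from auxiliary 5 and acid chloride 6. C6 is thus a defined centre from the start and is not left to a closing equilibration, whose outcome in the bicyclic enone cannot be predicted safely.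

## Alternatives that were turned down

**Alternative 1:** Ring B is removed by cutting O4–CH2 and O3–C3, which leads back to the para-quinol A2. Forward, a chiral phosphoric acid would build a hemiformal on the tertiary hydroxyl from a formaldehyde equivalent and direct its oxygen onto one of the two diastereotopic enone β-carbons, giving the cis-fused A1.
- For: A2 is an arene coupling and an oxidative dearomatisation away from simple materials. Ring B and C4 arise in one catalytic operation, and the formal is installed without the untested methylenation of the chosen route. On step count to the bicycle and on the acetal this alternative is stronger.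
- Against: the one-carbon aldehyde is the smallest and least discriminating partner for such a cascade. The choice between the enone arms is made next to the existing C8 centre, so it is a matched/mismatched problem. A1 also has the wrong oxidation pattern: C3 is sp3 and the remaining alkene is C5=C6. Reaching 20 would need reductive allylation at C6 and then dehydrogenation across C2–C3 of a β-alkoxy ketone, which readily opens by retro-oxa-Michael.
- Comparison: the chosen route is longer before ring closure, but C3 comes out of the key step at the correct carbonyl level and C6 is already in place.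

**Alternative 2:** The C4–C5 and O4–C1 bonds are cut. A triazolium carbene would turn the enal A4 into a homoenolate that adds to the ketone of the racemising ketoester A5 and lactonises to A3.
- For: it is convergent, uses racemic and trivial partners, and sets C4 and C8 in one step with no auxiliary. In this it is stronger than the chosen route.
- Against: an α-branched enal is a poor homoenolate precursor, and protonation of its acyl azolium creates C6 without control. Three centres would therefore be decided in one event, with the dynamic resolution of C8 as an added requirement. A3 also still lacks C2; the ester must become a methyl ketone and close onto the lactone to reach hydroxy-dione 19, so the same endgame follows.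
- Comparison: the chosen route spends more steps, but it leaves only C4 to the catalyst because C8 and C6 come from well-understood enolate alkylations.

**Alternative 3:** The C1–C2 and C1–C6 bonds are cut, with C1 taken from the gas phase. A divalent palladium precatalyst would insert into the alkenyl iodide A7, carbonylate, acylpalladate the allyl group 6-exo and eliminate to the exocyclic enone A6.
- For: ring B and C4 exist before ring A closes, the cyclisation creates no stereocentre, and it gives the enone oxidation level directly. A single conjugate addition of a vinyl nucleophile would finish the allyl group. The key step is therefore free of stereochemical risk, which is stronger than the chosen route.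
- Against: the problem moves into A7. Its quaternary C4 (oxygen, allyl, C8) must be made selectively in acyclic form, and a geometrically defined iodo enol ether must be built inside a formal. The exocyclic enone can isomerise into the ring, and C6 is finally set by protonation of an enolate.
- Comparison: the chosen route takes one stereochemical risk in its key step, but it forms the hardest centre in the ring-closing event and sets C6 early.

Key step: step 12

**Remarks before the steps**
- Compounds 1, 2, 5 and 6 are taken as commercial.
- Assumption: the (5aS,10bR) antipode of the triazolium salt is taken as the one whose facial preference coincides with Felkin–Anh attack on the C4 ketone. Both antipodes are available, so this pairing is a reagent choice.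
- Diol 16 is a mixture of epimers at the C4 carbinol; they converge on oxidation.

## Route

Step 1
Reactants: 1 (4R)-4-benzyl-3-propanoyl-1,3-oxazolidin-2-one; 2 5-(bromomethyl)-1,2,3-trimethoxybenzene
Product: 3 (4R)-4-benzyl-3-[(2S)-2-methyl-3-(3,4,5-trimethoxyphenyl)propanoyl]-1,3-oxazolidin-2-one
Conditions: NaN(SiMe3)2, THF, −78 °C; then 2, −78 → −20 °C
Reagents that add atoms: none
Why: Evans asymmetric alkylation; the chelated sodium Z-enolate is benzylated on the face opposite the C4 benzyl group of the auxiliary, which for the (4R) auxiliary should give the (S) centre that becomes C8.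

Step 2
Reactants: 3 (4R)-4-benzyl-3-[(2S)-2-methyl-3-(3,4,5-trimethoxyphenyl)propanoyl]-1,3-oxazolidin-2-one
Product: 4 S-ethyl (2S)-2-methyl-3-(3,4,5-trimethoxyphenyl)propanethioate
Conditions: EtSH, n-BuLi, THF, 0 °C
Reagents that add atoms: ethanethiol, CCS
Why: Thiolate transacylation of the N-acyl oxazolidinone at the exocyclic carbonyl; lithium ethanethiolate is a soft, weakly basic nucleophile, so the α-centre should not epimerise and the auxiliary is released intact.

Step 3
Reactants: 5 (4S)-4-benzyl-1,3-oxazolidin-2-one; 6 pent-4-enoyl chloride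
Product: 7 (4S)-4-benzyl-3-(pent-4-enoyl)-1,3-oxazolidin-2-one
Conditions: n-BuLi, THF, −78 °C; then 6, −78 → 0 °C
Reagents that add atoms: none
Why: N-acylation of the lithiated oxazolidinone by the acid chloride, a standard imide formation.

Step 4
Reactants: 7 (4S)-4-benzyl-3-(pent-4-enoyl)-1,3-oxazolidin-2-one
Product: 8 (4S)-4-benzyl-3-[(2R)-2-(hydroxymethyl)pent-4-enoyl]-1,3-oxazolidin-2-one
Conditions: TiCl4, i-Pr2NEt, CH2Cl2, 0 °C; then 1,3,5-trioxane, TiCl4, 0 °C
Reagents that add atoms: 1,3,5-trioxane, C1OCOCO1
Why: Evans titanium-enolate hydroxymethylation; the chelated Z-enolate takes up the TiCl4-activated formaldehyde unit anti to the auxiliary benzyl group, which should set C6 and bring in C5 as CH2OH.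

Step 5
Reactants: 8 (4S)-4-benzyl-3-[(2R)-2-(hydroxymethyl)pent-4-enoyl]-1,3-oxazolidin-2-one
Product: 9 (2R)-2-(hydroxymethyl)-N-methoxy-N-methylpent-4-enamide
Conditions: MeONHMe·HCl, AlMe3, CH2Cl2, −20 → 0 °C
Reagents that add atoms: N,O-dimethylhydroxylamine hydrochloride, CNOC.Cl
Why: Weinreb transamination of a β-hydroxy imide; the aluminium alkoxide of the free hydroxyl delivers the aluminium amide to the exocyclic carbonyl, so cleavage is regioselective and C6 is not touched.

Step 6
Reactants: 9 (2R)-2-(hydroxymethyl)-N-methoxy-N-methylpent-4-enamide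
Product: 10 tert-butyl (4R)-4-(hydroxymethyl)-3-oxohept-6-enoate
Conditions: t-BuOAc, LiN(i-Pr)2 (3.5 equiv each), THF, −78 °C; then 9, −78 → −40 °C; AcOH
Reagents that add atoms: tert-butyl acetate, CC(=O)OC(C)(C)C
Why: Crossed Claisen condensation of an ester enolate with a Weinreb amide; excess enolate first deprotonates the hydroxyl, and the chelated tetrahedral adduct persists until the quench, so the β-hydroxy ketone is never exposed to base. The tert-butyl ester is chosen so that the δ-hydroxyl does not lactonise.

Step 7
Reactants: 10 tert-butyl (4R)-4-(hydroxymethyl)-3-oxohept-6-enoate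
Product: 12 tert-butyl 2-{2-[(2R)-1-hydroxypent-4-en-2-yl]-1,3-dioxolan-2-yl}acetate, via trimethylsilyl ether 11 (not isolated)
Conditions: Me3SiOCH2CH2OSiMe3, Me3SiOTf (10 mol%), CH2Cl2, −78 → −20 °C; pyridine; then K2CO3, MeOH, 0 °C
Reagents that add atoms: 1,2-bis(trimethylsilyloxy)ethane, C[Si](C)(C)OCCO[Si](C)(C)C
Why: Noyori silyl-transfer ketalisation at low temperature, which avoids the enol-ether pathway that would epimerise C6. The primary hydroxyl picks up a trimethylsilyl group under the conditions and loses it in methanolic carbonate.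

Step 8
Reactants: 12 tert-butyl 2-{2-[(2R)-1-hydroxypent-4-en-2-yl]-1,3-dioxolan-2-yl}acetate
Product: 13 tert-butyl 2-{2-[(2S)-1-iodopent-4-en-2-yl]-1,3-dioxolan-2-yl}acetate
Conditions: I2, PPh3, imidazole, CH2Cl2, 0 °C → rt
Reagents that add atoms: iodine, II
Why: Appel-type iodination by SN2 displacement at the primary carbon of the alkoxyphosphonium salt; imidazole buffers the medium so ketal and tert-butyl ester survive. The descriptor changes only because iodine outranks oxygen.

Step 9
Reactants: 13 tert-butyl 2-{2-[(2S)-1-iodopent-4-en-2-yl]-1,3-dioxolan-2-yl}acetate; 4 S-ethyl (2S)-2-methyl-3-(3,4,5-trimethoxyphenyl)propanethioate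
Product: 15 tert-butyl 2-{2-[(4R,7S)-7-methyl-6-oxo-8-(3,4,5-trimethoxyphenyl)oct-1-en-4-yl]-1,3-dioxolan-2-yl}acetate, via alkylzinc iodide 14 (not isolated)
Conditions: Zn dust (activated with BrCH2CH2Br and Me3SiCl), THF/DMA, 40 °C; then 4, PdCl2(PPh3)2 (10 mol%), toluene, rt
Reagents that add atoms: none
Why: Fukuyama coupling; zinc inserts into the primary C–I bond to an alkylzinc iodide that tolerates ester, ketal and alkene and has no β-leaving group. Zerovalent palladium formed in situ adds into the thioester C–S bond, and transmetalation and reductive elimination give the ketone under neutral conditions, so C8 should keep its configuration.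

Step 10
Reactants: 15 tert-butyl 2-{2-[(4R,7S)-7-methyl-6-oxo-8-(3,4,5-trimethoxyphenyl)oct-1-en-4-yl]-1,3-dioxolan-2-yl}acetate
Product: 16 (2S,3RS,5R)-5-[2-(2-hydroxyethyl)-1,3-dioxolan-2-yl]-2-methyl-1-(3,4,5-trimethoxyphenyl)oct-7-en-3-ol
Conditions: LiAlH4, THF, 0 °C → rt
Reagents that add atoms: none
Why: Hydride reduction of the ester to the primary alcohol and of the ketone to the carbinol; ketal and alkene are inert, and the carbinol mixture is of no consequence.

Step 11
Reactants: 16 (2S,3RS,5R)-5-[2-(2-hydroxyethyl)-1,3-dioxolan-2-yl]-2-methyl-1-(3,4,5-trimethoxyphenyl)oct-7-en-3-ol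
Product: 17 2-{2-[(4R,7S)-7-methyl-6-oxo-8-(3,4,5-trimethoxyphenyl)oct-1-en-4-yl]-1,3-dioxolan-2-yl}acetaldehyde
Conditions: Dess–Martin periodinane (3 equiv), NaHCO3, CH2Cl2, 0 °C → rt
Reagents that add atoms: none
Why: Dess–Martin oxidation of both hydroxyls under buffered, non-enolising conditions should restore the C4 ketone and give the C3 aldehyde without epimerising C8 or opening the β-ketal.

Step 12
Reactants: 17 2-{2-[(4R,7S)-7-methyl-6-oxo-8-(3,4,5-trimethoxyphenyl)oct-1-en-4-yl]-1,3-dioxolan-2-yl}acetaldehyde
Product: 18 (8R,10R)-8-hydroxy-10-(prop-2-en-1-yl)-8-[(2S)-1-(3,4,5-trimethoxyphenyl)propan-2-yl]-1,4-dioxaspiro[4.5]decan-7-one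
Conditions: (5aS,10bR)-2-(pentafluorophenyl)-5a,10b-dihydro-4H,6H-indeno[2,1-b][1,2,4]triazolo[4,3-d][1,4]oxazin-2-ium tetrafluoroborate (15 mol%), Et3N (15 mol%), THF (0.05 M), rt
Reagents that add atoms: none
Why: Et3N frees the carbene, which adds to the unhindered aldehyde C3 and, after proton transfer, gives the Breslow enaminol; this acyl-anion equivalent attacks the C4 ketone, forms the C3–C4 bond, and collapse of the adduct releases the carbene and leaves the C3 ketone beside the C4 tertiary alcohol. The closest known reaction type is the carbene-catalysed enantioselective intramolecular crossed aldehyde–ketone benzoin that gives six-membered tertiary α-ketols. Ring A closes 6-exo-trig through a chair-like array with the C6 allyl group equatorial. The new centre C4 is controlled by the indane wall of the catalyst, which fixes the reacting face of the enaminol while its O–H is hydrogen-bonded to the ketone oxygen, and by Felkin–Anh attack anti to the C7 arm of C8, which for (8S) leads to (4R). The arrangement that keeps the triazolium anti to the branched C8 chain puts the new C4–O bond equatorial and the chain axial, that is trans to the allyl group as required. Chemoselectivity is secured because only the aldehyde can form a Breslow intermediate, C1 is masked as the dioxolane, and the C4 ketone is the only acceptor at six-membered distance. The weak amine base and the acidic pentafluorophenyl triazolium keep enolate concentrations low, which should suppress five-membered aldol closures, opening of the β-ketal and epimerisation of C8; after closure C8 is no longer α to a carbonyl.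

Step 13
Reactants: 18 (8R,10R)-8-hydroxy-10-(prop-2-en-1-yl)-8-[(2S)-1-(3,4,5-trimethoxyphenyl)propan-2-yl]-1,4-dioxaspiro[4.5]decan-7-one
Product: 19 (4R,6R)-4-hydroxy-6-(prop-2-en-1-yl)-4-[(2S)-1-(3,4,5-trimethoxyphenyl)propan-2-yl]cyclohexane-1,3-dione
Conditions: 2 M HCl, THF, rt
Reagents that add atoms: water, O
Why: Acid hydrolysis of the dioxolane, driven by enolisation of the resulting 1,3-dione; the dione enolises through C2, so C6 should keep its configuration, and the tertiary α-ketol has no low-energy dehydration path.

Step 14
Reactants: 19 (4R,6R)-4-hydroxy-6-(prop-2-en-1-yl)-4-[(2S)-1-(3,4,5-trimethoxyphenyl)propan-2-yl]cyclohexane-1,3-dione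
Product: 20 (6R,7aR)-6-(prop-2-en-1-yl)-7a-[(2S)-1-(3,4,5-trimethoxyphenyl)propan-2-yl]-7,7a-dihydro-1,3-benzodioxol-5(6H)-one
Conditions: CH2(OMe)2, TfOH (5 mol%), 4 Å molecular sieves, CH2Cl2, 0 °C → rt
Reagents that add atoms: dimethoxymethane, COCOC
Why: Proposed new method: acid-catalysed exchange of dimethoxymethane with the enol hydroxyl should give an enol methoxymethyl ether reversibly at O1 or O3, and only the O3 isomer can ionise to an oxocarbenium ion within reach of the tertiary O4 hydroxyl (5-exo closure), so the equilibrating mixture should drain into the cyclic formal while the sieves take up methanol; the closest known reaction types are acid-catalysed methylene acetal formation from 1,2-diols with dimethoxymethane and the formation of 1,3-dioxolan-4-ones from α-hydroxy acids and formaldehyde, of which this is the vinylogous case.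

## Compound list

1 | (4R)-4-benzyl-3-propanoyl-1,3-oxazolidin-2-one | CCC(=O)N1[C@H](Cc2ccccc2)COC1=O | starting material
2 | 5-(bromomethyl)-1,2,3-trimethoxybenzene | COc1cc(CBr)cc(OC)c1OC | starting material
3 | (4R)-4-benzyl-3-[(2S)-2-methyl-3-(3,4,5-trimethoxyphenyl)propanoyl]-1,3-oxazolidin-2-one | O=C([C@@H](C)Cc1cc(OC)c(OC)c(OC)c1)N1[C@H](Cc2ccccc2)COC1=O | intermediate
4 | S-ethyl (2S)-2-methyl-3-(3,4,5-trimethoxyphenyl)propanethioate | CCSC(=O)[C@@H](C)Cc1cc(OC)c(OC)c(OC)c1 | intermediate
5 | (4S)-4-benzyl-1,3-oxazolidin-2-one | O=C1OC[C@H](Cc2ccccc2)N1 | starting material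
6 | pent-4-enoyl chloride | C=CCCC(Cl)=O | starting material
7 | (4S)-4-benzyl-3-(pent-4-enoyl)-1,3-oxazolidin-2-one | C=CCCC(=O)N1[C@@H](Cc2ccccc2)COC1=O | intermediate
8 | (4S)-4-benzyl-3-[(2R)-2-(hydroxymethyl)pent-4-enoyl]-1,3-oxazolidin-2-one | O=C([C@H](CC=C)CO)N1[C@@H](Cc2ccccc2)COC1=O | intermediate
9 | (2R)-2-(hydroxymethyl)-N-methoxy-N-methylpent-4-enamide | CON(C)C(=O)[C@H](CC=C)CO | intermediate
10 | tert-butyl (4R)-4-(hydroxymethyl)-3-oxohept-6-enoate | CC(C)(C)OC(=O)CC(=O)[C@H](CC=C)CO | intermediate
11 | tert-butyl 2-{2-[(2R)-1-[(trimethylsilyl)oxy]pent-4-en-2-yl]-1,3-dioxolan-2-yl}acetate | CC(C)(C)OC(=O)CC1(OCCO1)[C@H](CC=C)CO[Si](C)(C)C | intermediate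
12 | tert-butyl 2-{2-[(2R)-1-hydroxypent-4-en-2-yl]-1,3-dioxolan-2-yl}acetate | CC(C)(C)OC(=O)CC1(OCCO1)[C@H](CC=C)CO | intermediate
13 | tert-butyl 2-{2-[(2S)-1-iodopent-4-en-2-yl]-1,3-dioxolan-2-yl}acetate | CC(C)(C)OC(=O)CC1(OCCO1)[C@H](CC=C)CI | intermediate
14 | {(2S)-2-[2-(2-tert-butoxy-2-oxoethyl)-1,3-dioxolan-2-yl]pent-4-en-1-yl}zinc iodide | CC(C)(C)OC(=O)CC1(OCCO1)[C@H](CC=C)C[Zn]I | intermediate
15 | tert-butyl 2-{2-[(4R,7S)-7-methyl-6-oxo-8-(3,4,5-trimethoxyphenyl)oct-1-en-4-yl]-1,3-dioxolan-2-yl}acetate | CC(C)(C)OC(=O)CC1(OCCO1)[C@H](CC=C)CC(=O)[C@@H](C)Cc2cc(OC)c(OC)c(OC)c2 | intermediate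
16 | (2S,3RS,5R)-5-[2-(2-hydroxyethyl)-1,3-dioxolan-2-yl]-2-methyl-1-(3,4,5-trimethoxyphenyl)oct-7-en-3-ol | OCCC1(OCCO1)[C@H](CC=C)CC(O)[C@@H](C)Cc2cc(OC)c(OC)c(OC)c2 | intermediate
17 | 2-{2-[(4R,7S)-7-methyl-6-oxo-8-(3,4,5-trimethoxyphenyl)oct-1-en-4-yl]-1,3-dioxolan-2-yl}acetaldehyde | O=CCC1(OCCO1)[C@H](CC=C)CC(=O)[C@@H](C)Cc2cc(OC)c(OC)c(OC)c2 | intermediate
18 | (8R,10R)-8-hydroxy-10-(prop-2-en-1-yl)-8-[(2S)-1-(3,4,5-trimethoxyphenyl)propan-2-yl]-1,4-dioxaspiro[4.5]decan-7-one | C=CC[C@@H]1C[C@@](O)([C@@H](C)Cc2cc(OC)c(OC)c(OC)c2)C(=O)CC13OCCO3 | intermediate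
19 | (4R,6R)-4-hydroxy-6-(prop-2-en-1-yl)-4-[(2S)-1-(3,4,5-trimethoxyphenyl)propan-2-yl]cyclohexane-1,3-dione | C=CC[C@@H]1C[C@@](O)([C@@H](C)Cc2cc(OC)c(OC)c(OC)c2)C(=O)CC1=O | intermediate
20 | (6R,7aR)-6-(prop-2-en-1-yl)-7a-[(2S)-1-(3,4,5-trimethoxyphenyl)propan-2-yl]-7,7a-dihydro-1,3-benzodioxol-5(6H)-one | C=CC[C@@H]1C[C@]2([C@@H](C)Cc3cc(OC)c(OC)c(OC)c3)OCOC2=CC1=O | target

## Step count and least certain steps

Total: 14 steps. Longest linear sequence: 12 steps (steps 3 to 14); steps 1 and 2 form the second branch.

**Step 14 (the unprecedented methylenation).**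
- Most likely failure: the methoxymethyl cation is captured elsewhere. O1 can be alkylated to a dead-end enol ether, the trimethoxyarene or the terminal alkene can be attacked, and the hindered tertiary hydroxyl may engage too slowly, so open methoxymethyl ethers and methylene-bridged dimers accumulate.
- Fallback (known chemistry, carbon anchored on O4 first), from 18 back to 20: MeOCH2Cl, i-Pr2NEt and Bu4NI in ClCH2CH2Cl at 60 °C should give (8R,10R)-8-(methoxymethoxy)-10-(prop-2-en-1-yl)-8-[(2S)-1-(3,4,5-trimethoxyphenyl)propan-2-yl]-1,4-dioxaspiro[4.5]decan-7-one F1. Aqueous AcOH at 40 °C should hydrolyse the dioxolane but spare the acetal, giving (4R,6R)-4-(methoxymethoxy)-6-(prop-2-en-1-yl)-4-[(2S)-1-(3,4,5-trimethoxyphenyl)propan-2-yl]cyclohexane-1,3-dione F2. BF3·OEt2 in CH2Cl2 at −20 °C should then ionise the methoxymethyl ether, and the only oxygen in reach of the O4-bound oxocarbenium ion is the O3 enol. This intramolecular transacetalisation, the known conversion of methoxymethyl ethers into cyclic formals by a neighbouring hydroxyl, should close ring B.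

**Step 12 (key step).**
- Most likely failure: poor facial selectivity at C4. The usual equatorial preference of the branched C8 chain in the closing chair opposes the trans relation to the C6 allyl group that catalyst and Felkin–Anh control favour. Base-mediated side reactions may also compete: five-membered aldol closure through C5 or C2, epimerisation of C8, and opening of the β-ketal. The recourse is the mirror-image triazolium salt.

**Step 9 (fragment union).**
- Most likely failure: slow zinc insertion into the β-branched iodide, or protodezincation and β-hydride loss outrunning acyl transfer to the α-branched thioester.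
- Fallback (polarity reversed: the iodide as electrophile, C4 as acyl anion), from 4 and 13 back to 15: Et3SiH and palladium on carbon should reduce 4 to (2S)-2-methyl-3-(3,4,5-trimethoxyphenyl)propanal F3. Propane-1,3-dithiol and BF3·OEt2 at −20 °C convert it into 2-[(2S)-1-(3,4,5-trimethoxyphenyl)propan-2-yl]-1,3-dithiane F4. Lithiation with t-BuLi in THF/HMPA at −78 °C and addition of 13 should give tert-butyl 2-{2-[(2R)-1-{2-[(2S)-1-(3,4,5-trimethoxyphenyl)propan-2-yl]-1,3-dithian-2-yl}pent-4-en-2-yl]-1,3-dioxolan-2-yl}acetate F5. MeI and CaCO3 in aqueous MeCN then unmask the ketone to 15.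

**Step 7 (ketalisation).**
- Most likely failure: interference by the free hydroxyl (silyl scrambling, retro-aldol loss of the hydroxymethyl carbon) and incomplete conversion of the enolisable β-keto ester; slower runs risk erosion at C6.
- Fallback (hydroxyl taken out of play before the ketone exists, dehydrative ketalisation instead of silyl transfer), from 9 back to 12: t-BuPh2SiCl and imidazole should give (2R)-2-{[(tert-butyldiphenylsilyl)oxy]methyl}-N-methoxy-N-methylpent-4-enamide F6. The Claisen condensation of step 6 then gives tert-butyl (4R)-4-{[(tert-butyldiphenylsilyl)oxy]methyl}-3-oxohept-6-enoate F7. Ethylene glycol, HC(OEt)3 and catalytic TsOH at rt give tert-butyl 2-{2-[(2R)-1-[(tert-butyldiphenylsilyl)oxy]pent-4-en-2-yl]-1,3-dioxolan-2-yl}acetate F8, and Bu4NF buffered with AcOH releases 12.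

## Further compounds

F1 | step 14 | (8R,10R)-8-(methoxymethoxy)-10-(prop-2-en-1-yl)-8-[(2S)-1-(3,4,5-trimethoxyphenyl)propan-2-yl]-1,4-dioxaspiro[4.5]decan-7-one | C=CC[C@@H]1C[C@@](OCOC)([C@@H](C)Cc2cc(OC)c(OC)c(OC)c2)C(=O)CC13OCCO3
F2 | step 14 | (4R,6R)-4-(methoxymethoxy)-6-(prop-2-en-1-yl)-4-[(2S)-1-(3,4,5-trimethoxyphenyl)propan-2-yl]cyclohexane-1,3-dione | C=CC[C@@H]1C[C@@](OCOC)([C@@H](C)Cc2cc(OC)c(OC)c(OC)c2)C(=O)CC1=O
F3 | step 9 | (2S)-2-methyl-3-(3,4,5-trimethoxyphenyl)propanal | O=C[C@@H](C)Cc1cc(OC)c(OC)c(OC)c1
F4 | step 9 | 2-[(2S)-1-(3,4,5-trimethoxyphenyl)propan-2-yl]-1,3-dithiane | C1CSC(SC1)[C@@H](C)Cc1cc(OC)c(OC)c(OC)c1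
F5 | step 9 | tert-butyl 2-{2-[(2R)-1-{2-[(2S)-1-(3,4,5-trimethoxyphenyl)propan-2-yl]-1,3-dithian-2-yl}pent-4-en-2-yl]-1,3-dioxolan-2-yl}acetate | CC(C)(C)OC(=O)CC1(OCCO1)[C@H](CC=C)CC2(SCCCS2)[C@@H](C)Cc3cc(OC)c(OC)c(OC)c3
F6 | step 7 | (2R)-2-{[(tert-butyldiphenylsilyl)oxy]methyl}-N-methoxy-N-methylpent-4-enamide | CON(C)C(=O)[C@H](CC=C)CO[Si](c1ccccc1)(c1ccccc1)C(C)(C)C
F7 | step 7 | tert-butyl (4R)-4-{[(tert-butyldiphenylsilyl)oxy]methyl}-3-oxohept-6-enoate | CC(C)(C)OC(=O)CC(=O)[C@H](CC=C)CO[Si](c1ccccc1)(c1ccccc1)C(C)(C)C
F8 | step 7 | tert-butyl 2-{2-[(2R)-1-[(tert-butyldiphenylsilyl)oxy]pent-4-en-2-yl]-1,3-dioxolan-2-yl}acetate | CC(C)(C)OC(=O)CC1(OCCO1)[C@H](CC=C)CO[Si](c1ccccc1)(c1ccccc1)C(C)(C)C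
A1 | alternative 1 | cis-7a-[(2S)-1-(3,4,5-trimethoxyphenyl)propan-2-yl]-3a,4-dihydro-1,3-benzodioxol-5(7aH)-one | O=C1C=C[C@]2([C@@H](C)Cc3cc(OC)c(OC)c(OC)c3)OCO[C@@H]2C1
A2 | alternative 1 | 4-hydroxy-4-[(2S)-1-(3,4,5-trimethoxyphenyl)propan-2-yl]cyclohexa-2,5-dien-1-one | O=C1C=CC(O)([C@@H](C)Cc2cc(OC)c(OC)c(OC)c2)C=C1
A3 | alternative 2 | ethyl 4-allyl-5-oxo-2-[(2S)-1-(3,4,5-trimethoxyphenyl)propan-2-yl]tetrahydrofuran-2-carboxylate | O=C1O[C@@](C(=O)OCC)([C@@H](C)Cc2cc(OC)c(OC)c(OC)c2)C[C@H]1CC=C
A4 | alternative 2 | 2-methylidenepent-4-enal | C=CCC(=C)C=O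
A5 | alternative 2 | ethyl 3-methyl-2-oxo-4-(3,4,5-trimethoxyphenyl)butanoate (racemic) | CCOC(=O)C(=O)C(C)Cc1cc(OC)c(OC)c(OC)c1
A6 | alternative 3 | (7aR)-6-methylidene-7a-[(2S)-1-(3,4,5-trimethoxyphenyl)propan-2-yl]-7,7a-dihydro-1,3-benzodioxol-5(6H)-one | C=C1C[C@]2([C@@H](C)Cc3cc(OC)c(OC)c(OC)c3)OCOC2=CC1=O
A7 | alternative 3 | (4R,5E)-5-(iodomethylidene)-4-(prop-2-en-1-yl)-4-[(2S)-1-(3,4,5-trimethoxyphenyl)propan-2-yl]-1,3-dioxolane | C=CC[C@]1([C@@H](C)Cc2cc(OC)c(OC)c(OC)c2)OCO/C1=C/I
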